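The runs are simulated with constants of no real substance, noise included.

**Slow start.** Slowness is what you see first. After 2.50 min the gamma run, this very flask of D followed so far, holds 3.3 % Z and 5.7 % L, and you are asked about 30 min.

- gamma: D 0.80 M; the very flask that is asked about, followed so far
- flask: D 0.80 M; time 30 min

- gamma (time / min: Z / %, L / %): 0.200: 0.2, 0.1; 0.333: 0, 0.6; 0.417: 0, 0.7; 0.667: 1.0, 0.7; 1.00: 1.3, 1.4; 1.50: 2.1, 2.1; 2.50: 3.3, 5.7

(each reading ± 0.3 percentage points)

- reactions considered so far: D <-> X; D <-> G; G -> L; G -> Z; G -> Q; Q -> J
- the reaction counts as stopped when no species that holds the D changes by six tenths of a point or more over the second half of the time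

1. the state of affairs at 30 min: stopped, and by what, or still going (all of D has reacted / forward and back rates have come level / it is still moving)
2. how much Z there is at 30 min, in percent of the D charged
3. how much L there is at 30 min, in percent of the D charged
4. how much X there is at 30 min, in percent of the D charged

**Two exits.** In the reactions considered, D goes reversibly to X and to G. G goes on to L, to Z and to Q, and Q gives J. So L and Z leave the same G. My number is 1.43: this is S, the selectivity factor, L made per Z made, summed over the gamma readings. A symmetric split has S = 1, and this reading stands above it, so L leads. Each reading carries 0.3 percentage points, so the second digit of S is soft. If both exits are first order in G, L in this flask should stay near S times Z as the run goes on.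

**One number?** S gives the split, not the clock. At the average pace up to the last gamma reading, Z and L together would take up the charge in 27.8 min. That is a little shorter than the 30 min asked about, but the pace should fall as D falls, so I expect this flask to be still moving at 30 min. S says nothing of X.

**The forecast.** It said it is still moving, with Z 21 % (13 % to 30 %), L 31 % (18 % to 46 %) and X 8 % (1 % to 25 %): “That gives L/Z of roughly 1.5, though this rests heavily on the last point.”

**The flask.** The state of the flask at 30 min: it is still moving, with Z 25.4 %, L 39.6 % and X 15.6 %. L stands 8.6 points above the forecast.

    D ⇌ X (K = 0.980, k = 0.00349 /s)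
    D ⇌ G (K = 0.450, k = 0.00197 /s)
    G → L (k = 0.00590 /s)
    G → Z (k = 0.00379 /s)
    G → Q (k = 6.54 × 10⁻⁴ /s)
    Q → J (k = 0.00771 /s)

**The split.** At 8.47 min in this flask G goes to L 1.6 times as fast as to Z. At 30 min the flask holds L and Z in the ratio 1.56. Carried over, S times Z gives 36.3 % of L here, against 39.6 % in the flask. In the neighbour flask, the same charge read at 2.0 h, S times its 36.2 % of Z gives 51.8 %, and that flask holds 56.4 % of L.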